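**Assumption (one line):** I read the SMILES as (2S)-5,7,4'-trihydroxy-8,3'-diprenylflavanone. The A-ring prenyl sits on C8, next to the ring oxygen, and C2 is S. I also assume (R)-t-Bu-PyOx delivers the (S)-flavanone; if the sense is reversed, the (S)-ligand is used.

## Retrosynthesis

1. The stereocentre and the C2–aryl bond are made together in the last step. An unprotected 2-unsubstituted chromone (**5**) undergoes Pd/PyOx asymmetric conjugate arylation with arylboronic acid **10**. This avoids the chalcone/oxa-Michael and naringenin-prenylation disconnections.
2. Chromone **5** comes from 5,7-dihydroxychromone by 7-O-allylation, Claisen rearrangement to C8, and cross-metathesis of the allyl group to prenyl. The chromone (pyranone) ring is formed first, from phloroacetophenone.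
3. Boronic acid **10** comes from 4-bromophenol by O-allylation, Claisen, cross-metathesis to prenyl, and Br/Li exchange with borylation.
4. Ring order: the A ring is commercial; the pyranone ring closes in Step 1; the B ring is attached, with C2 set, in the final step. There are no protecting groups.

## Route

**Step 1**
Reactants: **1** 2,4,6-trihydroxyacetophenone (phloroacetophenone)
Product: **2** 5,7-dihydroxychromone
Conditions: (i) DMF-DMA, toluene, 80 °C; (ii) 2 M HCl, THF/H2O, 60 °C
Reagents that add atoms: N,N-dimethylformamide dimethyl acetal, CN(C)C(OC)OC (supplies C2–H of the chromone)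
Why: Enaminone formation at the acetyl methyl, then acid-mediated cyclisation of the 2-OH onto the enaminone with loss of Me2NH, is a standard chromone synthesis (enaminone route). The temperature is kept low to avoid O-methylation.

**Step 2**
Reactants: **2**
Product: **3** 7-(allyloxy)-5-hydroxychromone
Conditions: allyl bromide (1.1 equiv), K2CO3 (1.1 equiv), acetone, reflux
Reagents that add atoms: allyl bromide, C=CCBr
Why: The 7-OH is the most acidic phenol, and the 5-OH is locked in a hydrogen bond to C4=O, so Williamson O-alkylation is selective for C7.

**Step 3**
Reactants: **3**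
Product: **4** 8-allyl-5,7-dihydroxychromone
Conditions: PhNEt2, 200 °C (sealed tube or microwave), 1–2 h
Reagents that add atoms: none
Why: An aromatic Claisen [3,3] rearrangement; the allyl group migrates ortho to the 7-oxygen. C8 is favoured over C6 by π-bond fixation in the 5-hydroxychromone (C7=C8 has higher bond order), and the minor 6-allyl isomer is removed by chromatography.

**Step 4**
Reactants: **4**
Product: **5** 5,7-dihydroxy-8-prenylchromone
Conditions: 2-methyl-2-butene (20 equiv), Hoveyda–Grubbs II (5 mol%), 1,4-benzoquinone (10 mol%), CH2Cl2, 40 °C, sealed tube
Reagents that add atoms: 2-methyl-2-butene, CC=C(C)C (supplies the =CMe2 terminus; propene is lost)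
Why: Cross-metathesis of the terminal allyl alkene with excess 2-methyl-2-butene converts allyl to prenyl, and benzoquinone suppresses Ru–H isomerisation. The electron-poor chromone C2=C3 is inert to the catalyst.

**Step 5**
Reactants: **6** 4-bromophenol
Product: **7** 1-(allyloxy)-4-bromobenzene
Conditions: allyl bromide, K2CO3, acetone, reflux
Reagents that add atoms: allyl bromide, C=CCBr
Why: Williamson etherification of a phenoxide.

**Step 6**
Reactants: **7**
Product: **8** 2-allyl-4-bromophenol
Conditions: neat (or PhNEt2), 200 °C
Reagents that add atoms: none
Why: Aromatic Claisen rearrangement; the para position is blocked by Br, so the allyl group goes ortho.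

**Step 7**
Reactants: **8**
Product: **9** 4-bromo-2-prenylphenol
Conditions: 2-methyl-2-butene (20 equiv), Grubbs II (5 mol%), CH2Cl2, 40 °C
Reagents that add atoms: 2-methyl-2-butene, CC=C(C)C
Why: Cross-metathesis converts allyl to prenyl. The free phenol and the aryl bromide are tolerated.

**Step 8**
Reactants: **9**
Product: **10** (4-hydroxy-3-prenylphenyl)boronic acid
Conditions: (i) n-BuLi (2.2 equiv), THF, −78 °C; (ii) B(OMe)3; (iii) aq. NH4Cl, then pH ≈ 5
Reagents that add atoms: trimethyl borate, COB(OC)OC (supplies B; the OMe groups are hydrolysed to B(OH)2)
Why: The first equivalent of BuLi forms the phenoxide, the second does Br/Li exchange, and the aryllithium is trapped as a borate ester and hydrolysed. The trisubstituted prenyl alkene is untouched, and mild workup avoids cyclisation of the prenylphenol.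

**Step 9**
Reactants: **5** 5,7-dihydroxy-8-prenylchromone; **10** (4-hydroxy-3-prenylphenyl)boronic acid
Product: **11** (2S)-5,7,4'-trihydroxy-8,3'-diprenylflavanone (euchrestaflavanone A)
Conditions: Pd(OCOCF3)2 (10 mol%), (R)-t-Bu-PyOx (12 mol%), NH4PF6 (20 mol%), **10** (3 equiv), ClCH2CH2Cl, 60 °C, air, 24–48 h
Reagents that add atoms: none (the aryl group comes from reactant **10**)
Why: Pd(II)/PyOx-catalysed asymmetric conjugate arylation; the chiral Pd–aryl adds across the chromone C2=C3 bond, with aryl going to the β-carbon C2, and the Pd enolate is protonated, so the (S)-C2 centre is set at migratory insertion and is not touched afterwards.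
Proposed new method: This extends Pd/PyOx arylboronic-acid conjugate addition (known for β-substituted cyclic enones, and for simple chromones giving flavanones) to an unprotected, electron-rich 5,7-dihydroxy-8-prenylchromone. Mechanism: transmetalation to cationic [(PyOx)Pd(TFA)]+, enantiodetermining syn-carbopalladation, then protonolysis by ArB(OH)2/H2O/TFA regenerates Pd(II) with no net redox change. The 5-OH···O=C4 hydrogen bond activates the enone, and the hindered trisubstituted prenyl alkenes should not insert competitively (an allyl arene would, which is why prenyl is installed beforehand).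

## Compound list

| No. | Name | SMILES | Role |
|---|---|---|---|
| 1 | 2,4,6-Trihydroxyacetophenone | CC(=O)c1c(O)cc(O)cc1O | starting material |
| 2 | 5,7-Dihydroxychromone | O=c1ccoc2cc(O)cc(O)c12 | intermediate |
| 3 | 7-(Allyloxy)-5-hydroxychromone | C=CCOc1cc(O)c2c(=O)ccoc2c1 | intermediate |
| 4 | 8-Allyl-5,7-dihydroxychromone | C=CCc1c(O)cc(O)c2c(=O)ccoc12 | intermediate |
| 5 | 5,7-Dihydroxy-8-prenylchromone | CC(C)=CCc1c(O)cc(O)c2c(=O)ccoc12 | intermediate |
| 6 | 4-Bromophenol | Brc1ccc(O)cc1 | starting material |
| 7 | 1-(Allyloxy)-4-bromobenzene | C=CCOc1ccc(Br)cc1 | intermediate |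
| 8 | 2-Allyl-4-bromophenol | C=CCc1cc(Br)ccc1O | intermediate |
| 9 | 4-Bromo-2-prenylphenol | CC(C)=CCc1cc(Br)ccc1O | intermediate |
| 10 | (4-Hydroxy-3-prenylphenyl)boronic acid | CC(C)=CCc1cc(B(O)O)ccc1O | intermediate |
| 11 | Euchrestaflavanone A, (2S)-5,7,4'-trihydroxy-8,3'-diprenylflavanone | CC(C)=CCc1cc([C@@H]2CC(=O)c3c(O)cc(O)c(CC=C(C)C)c3O2)ccc1O | target |

**Total steps:** 9 (4 on the chromone branch, 4 on the boronic acid branch, 1 coupling).
**Longest linear sequence:** 5 steps (1 → 2 → 3 → 4 → 9), counted from phloroacetophenone.

## Three steps most likely to fail

1. **Step 9, asymmetric arylation of the unprotected chromone.** The 7-OH makes the chromone a vinylogous acid, so it may be unreactive, and the ee is uncertain.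
   Fallback: change to the chalcone route. Make 2'-hydroxychalcone from 8-prenyl-phloroacetophenone and 4-hydroxy-3-prenylbenzaldehyde, then close the ring with a bifunctional cinchona-thiourea/squaramide oxa-Michael cyclisation, or with chalcone isomerase.
2. **Step 3, Claisen regioselectivity (C8 vs C6) and thermal decomposition.**
   Fallback: start from C-prenylated phloroacetophenone (prenyl bromide, aqueous KOH), which is a different way to place the A-ring prenyl. Annulate with DMF-DMA and separate the 8- and 6-prenyl chromones, or first brominate C8 and install the prenyl group by cross-coupling.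
3. **Steps 4 and 7, cross-metathesis with 2-methyl-2-butene.** Ru–H isomerisation to the propenyl compound and catalyst poisoning by the polyphenolic chromone are the risks.
   Fallback: replace cross-metathesis with ozonolysis of the allyl group to ArCH2CHO followed by Wittig olefination with Ph3P=CMe2. This is most practical on the simple aryl fragment **8**; for the chromone, protect the phenols first.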